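The numbers of this flask belong to no real substance; no experiment stands behind them.

I start from the easy step, substrate to product, and then follow what stands beside it.

| setting | south-west | south-east |
|---|---|---|
| substrate | 0.066 M | 0.066 M |
| remark | a single well-mixed tank run continuously and read at steady state, 15 s in it on average | everything together in a closed stirred flask, run for 15 s |
| time |  | 15 s |

    substrate → product (k1 = 0.74 /s)
    substrate → intermediate A (k2 = 0.020 /s)
    substrate → intermediate B (k3 = 0.058 /s)
    intermediate B ⇌ intermediate C (K4 = 0.86, k4 = 0.11 /s)
    intermediate A ⇌ intermediate B (K5 = 0.46, k5 = 0.51 /s)

- the set-up with the highest amount of product at the outlet or at the end, in percent of the substrate put in ("none" if the first two lie within 2 percentage points) (south-west / south-east / none)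
- amount of product at the outlet or at the end, in percent of the substrate put in, south-west
- amount of product at the outlet or at the end, in percent of the substrate put in, south-east

- the stated concentrations are those of everything mixed, before any reaction; amounts are the same in each set-up
- run time (south-east): 15 s

**First instants.** I watch the closed flask, south-east. The charge is all substrate. The step to product alone halves it in 0.94 s, faster than the step to intermediate B at 12.0 s or the step to intermediate A at 35 s. Each step leaving substrate is first-order in substrate, so the substrate fraction cancels from their ratio. I therefore carry the product share, or selectivity: the rate constant to product over the sum of the rate constants leaving substrate, 90.5%.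

**The middle.** In south-east, the steps together halve substrate in 0.847 s. Intermediate A receives 2.44% of the charge and intermediate B 7.09%. Their exchange relaxes in 0.428 s, faster than the forward half-life of 6.3 s from intermediate B to intermediate C. The scheme draws no arrow from an intermediate to product or substrate.

**The end.** The summed constant 0.818 /s times 15 s is 12.3. South-east therefore keeps <0.001% of its substrate, and I commit to 90.5% product. The tank, south-west, passes 7.54% of its substrate unreacted, so I commit to 83.6% there. South-east leads by 6.9 percentage points, above the margin. Two numbers get me there: the share and the fraction converted.

**The forecast.** It names south-east, with 83.7% for south-west and 90.5% for south-east, holding that “the intermediates never return to it”. Its south-west figure stands close to mine, and its south-east figure matches mine.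

**At rest?** The simulation puts south-east ahead, with 90.5% against 83.6% in south-west. South-east holds 0% substrate after 15.0 s. The share 90.5% carries to a neighbour of south-east charged with 0.017 M, a quarter of the amount, and that flask gives 90.5%. Left for 150 s, south-east still stands at 90.5% product. Intermediate A moves from 5.30% to 5.14%, and intermediate C rises from 1.82% to 2.03%.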